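Ring B (C5–C10) is cut at its C8 carbonyl. This carbon has C9, bound to the quaternary C10, on one side and C7 on the other, so it is brought in as carbon monoxide when the C5–C9 bond of a cyclopropane is opened whose C5 carries the C6=C7 vinyl group. One rhodium-catalysed carbonylative ring expansion forms C8–C9 and C7–C8, closes ring B as the Δ5-8-ketone and carries the C10 configuration through. The precursor is the silyl ether of 6-methyl-1-vinylbicyclo[4.1.0]heptan-2-ol, made by CBS reduction and hydroxyl-directed Simmons–Smith cyclopropanation. The same carbinol later directs the hydrogenation that sets C5 and then becomes the C4 ketone that takes the methyl group.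

Key step: step 6

Remark: carbons are numbered as in eudesmane (ring A = C1–C5 and C10, ring B = C5–C10, C11–C13 on C7, C14 on C10, C15 on C4), β is the face of the C10 methyl group, and the (S)-oxazaborolidine is assumed to give the (R)-carbinol 3, as it does with other 2-halocycloalk-2-enones.

Step 1
Reactants: 1 3-methylcyclohex-2-en-1-one
Product: 2 2-iodo-3-methylcyclohex-2-en-1-one
Conditions: I2, pyridine, CH2Cl2, 0 °C → rt
Reagents that add atoms: iodine, II
Why: α-Iodination of an enone by the iodine–pyridine addition–elimination sequence (pyridine adds at C3, the enolate is iodinated, pyridine leaves) should place the halogen only on the α-carbon.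

Step 2
Reactants: 2 2-iodo-3-methylcyclohex-2-en-1-one
Product: 3 (R)-2-iodo-3-methylcyclohex-2-en-1-ol
Conditions: (S)-2-methyl-CBS-oxazaborolidine (20 mol%), BH3·SMe2, THF, −20 °C; MeOH
Reagents that add atoms: none
Why: Corey–Bakshi–Shibata reduction, in which the iodine-bearing alkene carbon acts as the large group, so the (S)-catalyst should deliver hydride to one carbonyl face and give the (R)-carbinol, the only stereocentre made with an external chiral reagent.

Step 3
Reactants: 3 (R)-2-iodo-3-methylcyclohex-2-en-1-ol, 4 potassium vinyltrifluoroborate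
Product: 5 (R)-3-methyl-2-vinylcyclohex-2-en-1-ol
Conditions: PdCl2(dppf) (5 mol%), Cs2CO3, THF/H2O 9:1, 70 °C
Reagents that add atoms: potassium vinyltrifluoroborate, [K+].C=C[B-](F)(F)F
Why: Suzuki–Miyaura coupling of an alkenyl iodide with a vinyltrifluoroborate tolerates the free allylic hydroxyl and does not touch the carbinol centre.

Step 4
Reactants: 5 (R)-3-methyl-2-vinylcyclohex-2-en-1-ol, 6 diiodomethane
Product: 7 (1R,2R,6R)-6-methyl-1-vinylbicyclo[4.1.0]heptan-2-ol (hydroxyl cis to the cyclopropane CH2)
Conditions: Et2Zn (2 equiv), CH2Cl2, −20 → 0 °C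
Reagents that add atoms: diiodomethane, ICI
Why: Hydroxyl-directed Simmons–Smith cyclopropanation, in which the zinc alkoxide delivers the methylene to the adjacent, more electron-rich ring alkene on the face of the oxygen, which sets C5 and the quaternary C10 (methyl trans to the oxygen) and should leave the more remote, less nucleophilic vinyl group.

Step 5
Reactants: 7 (1R,2R,6R)-6-methyl-1-vinylbicyclo[4.1.0]heptan-2-ol
Product: 8 tert-butyldimethyl{[(1R,2R,6R)-6-methyl-1-vinylbicyclo[4.1.0]heptan-2-yl]oxy}silane
Conditions: TBSCl, imidazole, DMF, 40 °C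
Reagents that add atoms: tert-butyldimethylsilyl chloride, CC(C)(C)[Si](C)(C)Cl
Why: Standard silylation of a secondary alcohol masks the hydroxyl for the carbonylation and the ketalisation.

Step 6
Reactants: 8 tert-butyldimethyl{[(1R,2R,6R)-6-methyl-1-vinylbicyclo[4.1.0]heptan-2-yl]oxy}silane, 9 carbon monoxide
Product: 10 (4R,10R)-4α-(tert-butyldimethylsilyloxy)-10β-methyl-Δ5-octalin-8-one
Conditions: [Rh(CO)2Cl]2 (5 mol%), CO (1 atm), toluene, 80 °C
Reagents that add atoms: carbon monoxide, [C-]#[O+]
Why: Monovalent rhodium binds the vinyl group and adds oxidatively into the neighbouring C5–C9 bond, which gives a σ-alkyl π-allyl rhodacycle (Rh–C9 and the C5–C6–C7 allyl unit); CO then inserts into the Rh–C9 bond and reductive elimination joins the acyl carbon to the allyl terminus C7, so that C8–C9 and C7–C8 are formed and the alkene ends at C5=C6. The closest known reaction type is the rhodium-catalysed [5+1] cycloaddition of vinylcyclopropanes with CO, together with the related iron carbonyl carbonylation of alkenylcyclopropanes. Ring B is closed in a formal [5+1] mode by reductive elimination from the acyl rhodacycle, with release of cyclopropane strain as the driving force. No stereocentre is made: C10 keeps the configuration fixed in step 4 because none of its bonds is broken, and C4 is a spectator. The step needs site selectivity between C5–C9 and the ring-fusion bond C5–C10, which the unsubstituted methylene C9 should secure (insertion at the quaternary C10 would give a tertiary alkyl rhodium and a bridged ring), and it needs the alkene to stay β,γ, which the neutral, base-free conditions favour.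

Step 7
Reactants: 10 (4R,10R)-4α-(tert-butyldimethylsilyloxy)-10β-methyl-Δ5-octalin-8-one
Product: 11 4α-(tert-butyldimethylsilyloxy)-8,8-ethylenedioxy-10β-methyl-Δ5-octalin
Conditions: (TMSOCH2)2, TMSOTf (5 mol%), CH2Cl2, −78 °C; pyridine
Reagents that add atoms: 1,2-bis(trimethylsilyloxy)ethane, C[Si](C)(C)OCCO[Si](C)(C)C
Why: Ketalisation with the bis-silyl ether of ethylene glycol and catalytic TMSOTf at low temperature protects C8 without cleaving the silyl ether or moving the C5=C6 bond, and it removes the acidic C7 hydrogens from which a vinylogous elimination of the C4 oxygen could start.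

Step 8
Reactants: 11 4α-(tert-butyldimethylsilyloxy)-8,8-ethylenedioxy-10β-methyl-Δ5-octalin
Product: 12 8,8-ethylenedioxy-10β-methyl-Δ5-octalin-4α-ol
Conditions: Bu4NF, THF, 0 °C → rt
Reagents that add atoms: none
Why: Fluoride-mediated desilylation frees the allylic alcohol, and the ketal is inert to the basic fluoride.

Step 9
Reactants: 12 8,8-ethylenedioxy-10β-methyl-Δ5-octalin-4α-ol
Product: 13 8,8-ethylenedioxy-10β-methyl-trans-decalin-4α-ol (5α-H)
Conditions: H2 (1 atm), [Ir(cod)(PCy3)(py)]PF6 (5 mol%), CH2Cl2, rt
Reagents that add atoms: none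
Why: Hydroxyl-directed homogeneous hydrogenation, in which the cationic iridium catalyst binds the C4 hydroxyl and delivers H2 to the α face of C5=C6 on which that hydroxyl lies, which is also the face away from the C10 methyl, so H-5 should enter trans to the angular methyl and give the trans-decalin.

Step 10
Reactants: 13 8,8-ethylenedioxy-10β-methyl-trans-decalin-4α-ol
Product: 14 8,8-ethylenedioxy-10β-methyl-trans-decalin-4-one (5α-H)
Conditions: Dess–Martin periodinane, NaHCO3, CH2Cl2, 0 °C → rt
Reagents that add atoms: none
Why: Dess–Martin oxidation of a secondary alcohol under buffered, non-enolising conditions should give the C4 ketone without epimerising the adjacent C5.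

Step 11
Reactants: 14 8,8-ethylenedioxy-10β-methyl-trans-decalin-4-one
Product: 15 8,8-ethylenedioxy-3α-hydroxy-10β-methyl-trans-decalin-4-one
Conditions: KN(SiMe3)2, THF, −78 °C; 3-phenyl-2-(phenylsulfonyl)oxaziridine, −78 °C; NH4Cl aq
Reagents that add atoms: 3-phenyl-2-(phenylsulfonyl)oxaziridine, O=S(=O)(c1ccccc1)N1OC1c1ccccc1
Why: Kinetic deprotonation takes a C3 methylene proton and not the hindered C5 methine, and Davis oxidation of the enolate should bring in the hydroxyl from the α face, anti to the C10 methyl; this C3 centre is reset in steps 13 and 14, so either epimer serves.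

Step 12
Reactants: 15 8,8-ethylenedioxy-3α-hydroxy-10β-methyl-trans-decalin-4-one, 16 methylmagnesium bromide
Product: 17 8,8-ethylenedioxy-4α,10β-dimethyl-trans-decalin-3α,4β-diol
Conditions: MeMgBr (4 equiv), THF, −78 → 0 °C; NH4Cl aq
Reagents that add atoms: methylmagnesium bromide, C[Mg]Br
Why: Grignard addition to a hindered cyclohexanone, in which the axial β trajectory at C4 is closed by the syn-axial C10 methyl, so the methyl group should enter equatorially from the α face and give the axial 4β-hydroxyl and 4α-methyl of the target; the first equivalent only deprotonates the C3 hydroxyl.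

Step 13
Reactants: 17 8,8-ethylenedioxy-4α,10β-dimethyl-trans-decalin-3α,4β-diol
Product: 18 8,8-ethylenedioxy-4β-hydroxy-4α,10β-dimethyl-trans-decalin-3-one
Conditions: IBX, DMSO, rt
Reagents that add atoms: none
Why: IBX oxidation converts the secondary hydroxyl of a 1,2-diol into the ketone without glycol cleavage and cannot touch the tertiary hydroxyl.

Step 14
Reactants: 18 8,8-ethylenedioxy-4β-hydroxy-4α,10β-dimethyl-trans-decalin-3-one
Product: 20 3β,4β-dihydroxy-4α,10β-dimethyl-trans-decalin-8-one, via ketal diol 19 (not isolated)
Conditions: NaBH4, MeOH, −20 °C; then 1 M HCl, THF, rt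
Reagents that add atoms: water, O
Why: Borohydride reduction of a cyclohexanone by axial attack, with hydride entering C3 from the α face, anti to the axial C4–O bond (Felkin–Anh) and away from the C10 methyl, should give the equatorial 3β-alcohol cis to the 4β-hydroxyl, and the dilute acid then hydrolyses the dioxolane, which is no longer needed.

Step 15
Reactants: 20 3β,4β-dihydroxy-4α,10β-dimethyl-trans-decalin-8-one, 21 angelic acid
Product: 22 3β-angeloyloxy-4β-hydroxy-4α,10β-dimethyl-trans-decalin-8-one
Conditions: angelic acid, 2,4,6-trichlorobenzoyl chloride, Et3N, toluene, rt; then 20, 75 °C (no DMAP)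
Reagents that add atoms: angelic acid, C/C=C(/C)C(=O)O
Why: Yamaguchi esterification through the mixed 2,4,6-trichlorobenzoic anhydride, run without a nucleophilic catalyst, is the usual way to attach an angelate without Z-to-E isomerisation to the tiglate, and only the secondary 3β-hydroxyl should react because the tertiary axial one is too hindered.

Step 16
Reactants: 22 3β-angeloyloxy-4β-hydroxy-4α,10β-dimethyl-trans-decalin-8-one, 23 acetic anhydride
Product: 24 4β-acetoxy-3β-angeloyloxy-4α,10β-dimethyl-trans-decalin-8-one
Conditions: Ac2O, Sc(OTf)3 (5 mol%), MeCN, −20 °C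
Reagents that add atoms: acetic anhydride, CC(=O)OC(C)=O
Why: Lewis acid-catalysed acylation with Sc(OTf)3 and acetic anhydride is among the few methods that esterify hindered tertiary alcohols at low temperature, where elimination and angelate isomerisation are slow; the angelate already on O3 rules out acyl migration to that oxygen.

Step 17
Reactants: 24 4β-acetoxy-3β-angeloyloxy-4α,10β-dimethyl-trans-decalin-8-one, 25 acetone
Product: 26 4β-acetoxy-3β-angeloyloxy-11-hydroxy-5α-eudesman-8-one (C7 epimers)
Conditions: LiN(i-Pr)2 (1.0 equiv), THF, −78 °C; ZnCl2; acetone, −78 → −40 °C; NH4Cl aq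
Reagents that add atoms: acetone, CC(C)=O
Why: Directed aldol addition, in which the amide base deprotonates the ketone at C7, the α-position remote from the quaternary C10, faster than it enolises the esters at −78 °C, and the zinc enolate adds to acetone; the C7 configuration is of no consequence because C7 becomes trigonal in step 18.

Step 18
Reactants: 26 4β-acetoxy-3β-angeloyloxy-11-hydroxy-5α-eudesman-8-one
Product: 28 4β-acetoxy-3β-angeloyloxy-5α-eudesm-7(11)-en-8-one, via tertiary mesylate 27 (not isolated)
Conditions: MsCl, Et3N, CH2Cl2, 0 °C; then DBU, rt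
Reagents that add atoms: none
Why: Mesylation through the sulfene followed by E1cB elimination of the β-mesyloxy ketone should give the conjugated isopropylidene ketone, and DBU brings any isopropenyl isomer into conjugation.

Step 19
Reactants: 28 4β-acetoxy-3β-angeloyloxy-5α-eudesm-7(11)-en-8-one
Product: 29 (3S,4R,5R,7S,10R)-4β-acetoxy-3β-angeloyloxy-7α-hydroxy-5α-eudesm-11-en-8-one (CNP0381775.1)
Conditions: KN(SiMe3)2 (0.95 equiv), THF, −78 → 0 °C, then −78 °C; 3-phenyl-2-(phenylsulfonyl)oxaziridine; AcOH, −78 °C
Reagents that add atoms: 3-phenyl-2-(phenylsulfonyl)oxaziridine, O=S(=O)(c1ccccc1)N1OC1c1ccccc1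
Why: Deconjugative Davis α-hydroxylation, in which brief equilibration with slightly less than one equivalent of base should give the linear dienolate (C8 enolate conjugated with C11=C12) that reacts at its α-carbon C7, and axial attack on the α face of the ring B enolate places the hydroxyl axial (7α) and the isopropenyl group equatorial (7β).

Compound list
1 | 3-methylcyclohex-2-en-1-one | CC1=CC(=O)CCC1 | starting material
2 | 2-iodo-3-methylcyclohex-2-en-1-one | CC1=C(I)C(=O)CCC1 | intermediate
3 | (R)-2-iodo-3-methylcyclohex-2-en-1-ol | CC1=C(I)[C@H](O)CCC1 | intermediate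
4 | potassium vinyltrifluoroborate | [K+].C=C[B-](F)(F)F | starting material
5 | (R)-3-methyl-2-vinylcyclohex-2-en-1-ol | C=CC1=C(C)CCC[C@H]1O | intermediate
6 | diiodomethane | ICI | starting material
7 | (1R,2R,6R)-6-methyl-1-vinylbicyclo[4.1.0]heptan-2-ol | C=C[C@]12C[C@@]1(C)CCC[C@H]2O | intermediate
8 | tert-butyldimethyl{[(1R,2R,6R)-6-methyl-1-vinylbicyclo[4.1.0]heptan-2-yl]oxy}silane | C=C[C@]12C[C@@]1(C)CCC[C@H]2O[Si](C)(C)C(C)(C)C | intermediate
9 | carbon monoxide | [C-]#[O+] | starting material
10 | (4R,10R)-4α-(tert-butyldimethylsilyloxy)-10β-methyl-Δ5-octalin-8-one | O=C1CC=C2[C@H](O[Si](C)(C)C(C)(C)C)CCC[C@]2(C)C1 | intermediate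
11 | 4α-(tert-butyldimethylsilyloxy)-8,8-ethylenedioxy-10β-methyl-Δ5-octalin | C1C=C2[C@](C)(CCC[C@H]2O[Si](C)(C)C(C)(C)C)CC13OCCO3 | intermediate
12 | 8,8-ethylenedioxy-10β-methyl-Δ5-octalin-4α-ol | C1C=C2[C@](C)(CCC[C@H]2O)CC13OCCO3 | intermediate
13 | 8,8-ethylenedioxy-10β-methyl-trans-decalin-4α-ol (5α-H) | C1C[C@@H]2[C@](C)(CCC[C@H]2O)CC13OCCO3 | intermediate
14 | 8,8-ethylenedioxy-10β-methyl-trans-decalin-4-one (5α-H) | C1C[C@@H]2[C@](C)(CCCC2=O)CC13OCCO3 | intermediate
15 | 8,8-ethylenedioxy-3α-hydroxy-10β-methyl-trans-decalin-4-one | C1C[C@@H]2[C@](C)(CC[C@@H](O)C2=O)CC13OCCO3 | intermediate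
16 | methylmagnesium bromide | C[Mg]Br | starting material
17 | 8,8-ethylenedioxy-4α,10β-dimethyl-trans-decalin-3α,4β-diol | C1C[C@@H]2[C@](C)(CC[C@@H](O)[C@]2(C)O)CC13OCCO3 | intermediate
18 | 8,8-ethylenedioxy-4β-hydroxy-4α,10β-dimethyl-trans-decalin-3-one | C1C[C@@H]2[C@](C)(CCC(=O)[C@]2(C)O)CC13OCCO3 | intermediate
19 | 8,8-ethylenedioxy-4α,10β-dimethyl-trans-decalin-3β,4β-diol (ketal diol, not isolated) | C1C[C@@H]2[C@](C)(CC[C@H](O)[C@]2(C)O)CC13OCCO3 | intermediate
20 | 3β,4β-dihydroxy-4α,10β-dimethyl-trans-decalin-8-one | C1C[C@@H]2[C@](C)(CC[C@H](O)[C@]2(C)O)CC1=O | intermediate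
21 | angelic acid, (Z)-2-methylbut-2-enoic acid | C/C=C(/C)C(=O)O | starting material
22 | 3β-angeloyloxy-4β-hydroxy-4α,10β-dimethyl-trans-decalin-8-one | C1C[C@@H]2[C@](C)(CC[C@H](OC(=O)/C(C)=C\C)[C@]2(C)O)CC1=O | intermediate
23 | acetic anhydride | CC(=O)OC(C)=O | starting material
24 | 4β-acetoxy-3β-angeloyloxy-4α,10β-dimethyl-trans-decalin-8-one | C1C[C@@H]2[C@](C)(CC[C@H](OC(=O)/C(C)=C\C)[C@]2(C)OC(C)=O)CC1=O | intermediate
25 | acetone | CC(C)=O | starting material
26 | 4β-acetoxy-3β-angeloyloxy-11-hydroxy-5α-eudesman-8-one (C7 not defined) | CC(C)(O)C1C[C@@H]2[C@](C)(CC[C@H](OC(=O)/C(C)=C\C)[C@]2(C)OC(C)=O)CC1=O | intermediate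
27 | 11-methanesulfonate of 26 (tertiary mesylate, not isolated) | CC(C)(OS(C)(=O)=O)C1C[C@@H]2[C@](C)(CC[C@H](OC(=O)/C(C)=C\C)[C@]2(C)OC(C)=O)CC1=O | intermediate
28 | 4β-acetoxy-3β-angeloyloxy-5α-eudesm-7(11)-en-8-one | CC(C)=C1C[C@@H]2[C@](C)(CC[C@H](OC(=O)/C(C)=C\C)[C@]2(C)OC(C)=O)CC1=O | intermediate
29 | (3S,4R,5R,7S,10R)-4β-acetoxy-3β-angeloyloxy-7α-hydroxy-5α-eudesm-11-en-8-one (CNP0381775.1) | C=C(C)[C@@]1(O)C[C@@H]2[C@](C)(CC[C@H](OC(=O)/C(C)=C\C)[C@]2(C)OC(C)=O)CC1=O | target

Total step count: 19. Longest linear sequence: 19 steps (1 → 29); all other reactants are commercial.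

Steps most likely to fail

Step 6. Oxidative addition into the fully substituted cyclopropane may be slow, so that the catalyst isomerises the vinylcyclopropane to dienes instead. The π-allyl intermediate may also lose the C4 silyloxy group by β-elimination, or the β,γ-enone may drift into conjugation. The fallback sets out from 8 and returns at 10 by the stoichiometric iron carbonyl route: irradiation (about 350 nm) with Fe(CO)5 under CO in 2-propanol. Photochemically generated Fe(CO)4 binds the vinyl group at low temperature, inserts into C5–C9 and collapses through an acyl π-allyl iron species to 10. This replaces a thermal catalytic cycloaddition by a photochemical, stoichiometric organoiron carbonylation, and it makes no new compound (F0).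

Step 19. Enolisation may occur at C9 or at the ester α-positions instead of giving the linear dienolate, the oxidant may attack the γ-carbon, or facial selectivity at C7 may be poor. The fallback sets out from 28 and uses no base: dye-sensitised photooxygenation (O2, tetraphenylporphyrin, visible light, CH2Cl2, −20 °C). In this Schenck ene reaction of the s-cis enone, singlet oxygen bonds to C7 and takes a hydrogen from a C11 methyl group, which should give 4β-acetoxy-3β-angeloyloxy-7α-hydroperoxy-5α-eudesm-11-en-8-one F1 after separation from isomeric ene products. Reduction with dimethyl sulfide returns to the route at 29.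

Step 16. The axial tertiary hydroxyl, syn-axial to the C10 methyl, may resist acylation or ionise and eliminate under the Lewis acid, and the angelate may isomerise. The fallback sets out from 20 and delivers the acetyl group intramolecularly. Trimethyl orthoacetate and PPTS in CH2Cl2 should give the cyclic 3,4-orthoacetate F2. Aqueous acetic acid opens it with the usual preference for the axial ester, which should give 4β-acetoxy-3β-hydroxy-4α,10β-dimethyl-trans-decalin-8-one F3. Angeloylation of the free 3β-hydroxyl under the conditions of step 15, with short reaction time and no excess base to limit acetyl migration, returns to the route at 24.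

Further compounds
F0 | step 6 | none | none
F1 | step 19 | 4β-acetoxy-3β-angeloyloxy-7α-hydroperoxy-5α-eudesm-11-en-8-one | C=C(C)[C@@]1(OO)C[C@@H]2[C@](C)(CC[C@H](OC(=O)/C(C)=C\C)[C@]2(C)OC(C)=O)CC1=O
F2 | step 16 | cyclic 3β,4β-(1-methoxyethylidene) orthoacetate of 20 (orthoester carbon not defined) | C1C[C@@H]2[C@](C)(CC[C@H](O3)[C@]2(C)OC3(C)OC)CC1=O
F3 | step 16 | 4β-acetoxy-3β-hydroxy-4α,10β-dimethyl-trans-decalin-8-one | C1C[C@@H]2[C@](C)(CC[C@H](O)[C@]2(C)OC(C)=O)CC1=O
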